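Remark: the locants O1, C2, C3, C4, C5, C9 (oxymethyl carbon on C3) and C7′ (benzylic CH2 on C4) are those of the target oxolane and are kept for the same atoms in every intermediate; TIPS = triisopropylsilyl, Tr = triphenylmethyl.

## Structural features

The target is the C9 stearate of (+)-lariciresinol. It has one oxolane ring (O1, C2, C3, C4, C5) carrying a 4-hydroxy-3-methoxyphenyl group on C2, the acyloxymethyl carbon C9 on C3 and a 4-hydroxy-3-methoxybenzyl group (through C7′) on C4, while C5 is an unsubstituted OCH2. C2, C3 and C4 are three contiguous stereocentres (2S,3R,4R), with the aryl group trans to C9 and C9 cis to the benzyl group. The C2–O1 bond is a benzylic ether activated by a para oxygen, so acid ionises it (epimerisation, Friedel–Crafts closure onto the second arene) and hydrogenolysis cleaves it. The free guaiacol units are easily oxidised, for example by periodate, and the fatty ester does not survive hydride or strong base. C2 can be set late, because it forms reversibly from a stabilised cation under the influence of C3. The real difficulty is the absolute configuration of the C3/C4 pair and their cis relationship, since neither centre can be epimerised afterwards. The key step exploits the 1,4-dioxygenated chain C5–C4–C3–C9: closed through C9 instead of C2 it is a γ-lactone with C4 as α-carbon, C3 as β-carbon and C2 and C7′ as exocyclic carbons. In that lactone the cis pair of the oxolane is the easily made trans pair.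

## Logic of the disconnections

**27 back to 26, then to 24 and 25.** The bonds cut are the two phenolic O–Si bonds and the acyl C–O9 bond. The ester goes on late because it would not survive hydride or organolithium chemistry. It goes on before the phenols are freed, so that 24 offers a single hydroxyl. This removes eighteen carbons and every chemoselectivity question in one cut. The forward demand is that desilylation of 26 spares the ester, which calls for buffered fluoride.

**24 back to 23.** The O1–C2 bond is cut. C2 is benzylic and para-oxygenated, so the bond can form from a cation that the C5 hydroxyl captures. This removes the ring and the need to set C2 independently, so 23 may be a mixture of carbinol epimers. The forward step must close through the C5 hydroxyl (five-membered) and not the C9 hydroxyl (four-membered), give the 2,3-trans isomer, and stop before the second arene attacks the cation.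

**23 back to 20.** C9 is extended by one carbon to a 1,2-diol. The extra carbon is what lets C9 be a ring carbon and a stereocentre of a lactone. The price is one sacrificial carbon. The forward cleavage needs a substrate with one 1,2-diol only, no sulfur and no free phenol.

**20 back to 19, 18 and 17.** These are changes of function only: the lactone C5(=O)–O bond and the C2 ketone are restored (19), the O–CPh3 bond is restored (18), and C2=O is replaced by its two C–S bonds (17). The order is chosen so that the trityl ether is removed while C2 is still a ketone. The acid-labile benzylic alcohol then never meets the detritylation acid, and the freed exocyclic hydroxyl cannot compete in a ring closure at C2. The dithiane must go before periodate is used, since periodate oxidises sulfides.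

**17 back to 8, 12 and 14.** The C2–C3 and C4–C7′ bonds are cut. This is the strategic cut: one operation unites three fragments of similar size and sets C3 and C4 from the single stereocentre of 8. A descriptor check confirms that the R enantiomer of 8 is required. Addition anti to its γ-substituent and alkylation anti to the new group give (3R,4R,5R)-17, whose C3 and C4 carry over unchanged as 3R,4R of 27. The forward step needs 1,4-addition, C-alkylation and two anti inductions.

**8 back to 7, 6, 4 with 5, then 3, 2 and 1.** The O–CPh3 bond, the lactone C–O bond, the C=C bond (Wittig) and finally C1–C3 of 1 are cut. The stereocentre of 8 is C5 of 1, so the R butenolide comes from an inexpensive chiral-pool compound without any asymmetric step. The forward demands are a Z-selective olefination and no base strong enough to deprotonate the γ-carbon of the butenolide.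

**12 back to 10 and 11; 14 back to 13, 10 and 9.** The two C–S bonds, the C–Br bond and the O–Si bond are cut. Both aryl fragments come from the same silylated aldehyde 10, itself one step from 9. The silyl ether must survive thioacetalisation, bromination and an organolithium.

## Other disconnections considered

**Alternative 1:** The cut is the C4–C7′ bond, made while C7′ is held temporarily on the C9 oxygen.
- Forward step: the enol ether alcohol A1 (C4=C5) would exchange with the aryl aldehyde dimethyl acetal A2 under a Lewis acid. The tethered oxocarbenium ion would be attacked by C4, closing a second oxolane (O, C9, C3, C4, C7′), and methanol would trap the cation at C5 to give A3.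
- In favour: the cis relationship of C9 and C7′ is imposed by the cis-fused bicyclic geometry. On this point the alternative is the better of the two, since the chosen plan depends on two consecutive anti inductions. It is equally convergent, and its key step forms a ring as well as a C–C bond.
- Against: A3 holds an acetal and two para-oxygenated benzylic ether bonds (C2–O1 and C7′–O). The target needs reductive removal of the C5 methoxy group, which leads to the symmetrical bis-silyl pinoresinol A4, and then hydrogenolysis of exactly one benzylic C–O bond. The first cleavage of A4 is unambiguous, but the second differs little in rate, and the Lewis acid used for the acetal reduction can ionise C2.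
- Comparison: A1 must carry the absolute configuration and needs its own asymmetric synthesis next to an acid-sensitive enol ether. The chosen plan takes its configuration from 1 and keeps cations away from the benzylic positions until the ring closure. Step counts after the key step would be similar.

**Alternative 2:** The cut is the ring C–O bond of a β-benzyl γ-lactone (O1–C5), traced to the prochiral cyclobutanone A5.
- Forward step: an enantioselective Baeyer–Villiger oxidation (H2O2 with a chiral Brønsted acid, Sc(OTf)3 with a chiral N,N′-dioxide ligand, or a monooxygenase) would insert oxygen next to one of the two enantiotopic CH2 groups. The Criegee intermediate would give A6 with C4 as R.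
- In favour: A5 should be reachable in about three steps from an allylarene (ketene cycloaddition, dechlorination). A6 would reach 23 in two more steps, by a trans-selective aldol addition of its enolate to 10 and hydride reduction, and would then join steps 16 to 18. That is roughly half the step count of the chosen plan, with no sacrificial carbon, no dithiane and no periodate. On step and atom economy this alternative is clearly the better one, and the final stages are the same.
- Against: the stereocentre is remote from the reacting carbonyl, so the enantiomeric purity depends entirely on catalyst–substrate matching for a flexible benzyl group. The chiral-pool route delivers full enantiopurity by construction. C3 would again be set by 1,2-anti induction, which is the same kind of control as the second induction of the chosen plan.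
- Comparison: shorter and more modern, but less certain in absolute stereocontrol. The chosen plan trades length for predictability.

**Alternative 3:** The cut is the C3–C4 bond, formed by radical cyclisation of the epoxy cinnamyl ether A7.
- Forward step: Cp2TiCl (trivalent titanium, from Cp2TiCl2 and zinc) would open the terminal epoxide homolytically to the C3 radical. This would cyclise 5-exo-trig onto the cinnamyl alkene, and the benzylic radical at C7′ would be reduced by a second equivalent and protonated, giving A8.
- In favour: A8 is identical with 24. One step would form the ring, the C3–C4 bond and both stereocentres, and deliver C9–OH and the C7′ methylene at the right oxidation level with no protecting group on C9. In step and redox economy this alternative is the better one. The preferred chair-like transition state (C2 aryl pseudo-equatorial) points to the 2,3-trans-3,4-cis product.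
- Against: the 3,4-cis preference of such 5-exo closures is usually moderate, so C4 epimers that are hard to separate are to be expected. C2 must come from a kinetic resolution or asymmetric synthesis of a very ionisation-prone para-oxygenated benzylic allylic alcohol. Reduction of the radical before cyclisation and β-elimination to an allylic alcohol would compete.
- Comparison: the alternative's key step builds one ring, one skeletal bond and two stereocentres; the chosen one builds no ring, two skeletal bonds and two stereocentres. The alternative is shorter, but the chosen plan rests on two anti inductions with strong steric bias and a chiral-pool stereocentre.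

Key step: step 11

## Route

Step 1
Reactants: 1 L-ascorbic acid
Product: 2 L-gulono-1,4-lactone
Conditions: H2 (3.5 bar), 10% Pd/C, H2O, 50 °C
Reagents that add atoms: none
Why: Heterogeneous catalytic hydrogenation of the enediol double bond; hydrogen is delivered cis from the face opposite the C4 side chain, giving the all-cis gulono lactone. The two new centres are sacrificial, since both carbons are excised in step 3.

Step 2
Reactants: 2 L-gulono-1,4-lactone
Product: 3 5,6-O-isopropylidene-L-gulono-1,4-lactone
Conditions: 2-methoxypropene, TsOH·H2O (cat.), DMF, 0 °C to rt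
Reagents that add atoms: 2-methoxypropene, COC(C)=C
Why: Kinetic acetonide formation with an enol ether selects the terminal 5,6-diol and leaves the ring 2,3-diol free for cleavage.

Step 3
Reactants: 3 5,6-O-isopropylidene-L-gulono-1,4-lactone
Product: 4 (S)-2,2-dimethyl-1,3-dioxolane-4-carbaldehyde
Conditions: NaIO4 (2 equiv), H2O, pH 5.5 (NaOH), 0 °C to rt
Reagents that add atoms: none
Why: Periodate glycol cleavage of the 2,3-diol, hydrolysis of the resulting glyoxylate ester and a second cleavage of the α-hydroxy aldehyde excise C1 to C3. The former C5 stereocentre is not touched and becomes the S-configured α-carbon of the aldehyde, which is used at once because it is configurationally labile.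

Step 4
Reactants: 4 (S)-2,2-dimethyl-1,3-dioxolane-4-carbaldehyde; 5 methyl (triphenylphosphoranylidene)acetate
Product: 6 methyl (Z)-3-[(4R)-2,2-dimethyl-1,3-dioxolan-4-yl]prop-2-enoate
Conditions: MeOH, 0 °C
Reagents that add atoms: none
Why: Wittig olefination with a stabilised ylide; with α-alkoxy aldehydes in methanol at low temperature the Z enoate should predominate, and this is the geometry that can lactonise. The stereocentre is untouched (the descriptor changes only because the priorities change).

Step 5
Reactants: 6 methyl (Z)-3-[(4R)-2,2-dimethyl-1,3-dioxolan-4-yl]prop-2-enoate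
Product: 7 (R)-5-(hydroxymethyl)furan-2(5H)-one
Conditions: H2SO4 (cat.), MeOH/H2O (10:1), rt
Reagents that add atoms: none
Why: Acid-catalysed acetonide hydrolysis followed by lactonisation (intramolecular transesterification) of the secondary hydroxyl onto the cis ester. No bond to the stereocentre is broken, and any E ester cannot cyclise and is separated as the polar diol.

Step 6
Reactants: 7 (R)-5-(hydroxymethyl)furan-2(5H)-one
Product: 8 (R)-5-(trityloxymethyl)furan-2(5H)-one
Conditions: TrCl, pyridine, CH2Cl2, 0 °C to rt
Reagents that add atoms: trityl chloride, ClC(c1ccccc1)(c1ccccc1)c1ccccc1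
Why: Tritylation of the primary alcohol (SN1 etherification). The weak base pyridine avoids deprotonation at the γ-carbon, which would racemise the butenolide, and the bulky ether later shields one face of the ring.

Step 7
Reactants: 9 vanillin
Product: 10 3-methoxy-4-(triisopropylsilyloxy)benzaldehyde
Conditions: TIPSCl, imidazole, DMF, rt
Reagents that add atoms: chlorotriisopropylsilane, CC(C)[Si](Cl)(C(C)C)C(C)C
Why: Imidazole-promoted silylation of the phenol. The hindered TIPS ether should withstand organolithium, hydride, periodate and catalytic acid and is removed by fluoride at the end.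

Step 8
Reactants: 10 3-methoxy-4-(triisopropylsilyloxy)benzaldehyde; 11 propane-1,3-dithiol
Product: 12 2-[3-methoxy-4-(triisopropylsilyloxy)phenyl]-1,3-dithiane
Conditions: BF3·OEt2 (cat.), CH2Cl2, 0 °C to rt
Reagents that add atoms: none
Why: Lewis-acid-catalysed thioacetalisation of the aldehyde gives the acyl-anion equivalent for C2.

Step 9
Reactants: 10 3-methoxy-4-(triisopropylsilyloxy)benzaldehyde
Product: 13 [3-methoxy-4-(triisopropylsilyloxy)phenyl]methanol
Conditions: NaBH4, EtOH/THF, 0 °C
Reagents that add atoms: none
Why: Borohydride reduction of the aldehyde; short reaction time at 0 °C keeps the aryl silyl ether intact.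

Step 10
Reactants: 13 [3-methoxy-4-(triisopropylsilyloxy)phenyl]methanol
Product: 14 3-methoxy-4-(triisopropylsilyloxy)benzyl bromide
Conditions: PBr3 (0.4 equiv), pyridine (cat.), Et2O, 0 °C; used at once
Reagents that add atoms: phosphorus tribromide, BrP(Br)Br
Why: Conversion of the benzylic alcohol into the bromide through its phosphite ester. The electron-rich bromide ionises easily, so it is made cold, not chromatographed and used the same day.

Step 11
Reactants: 8 (R)-5-(trityloxymethyl)furan-2(5H)-one; 12 2-[3-methoxy-4-(triisopropylsilyloxy)phenyl]-1,3-dithiane; 14 3-methoxy-4-(triisopropylsilyloxy)benzyl bromide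
Product: 17 (3R,4R,5R)-3-[3-methoxy-4-(triisopropylsilyloxy)benzyl]-4-{2-[3-methoxy-4-(triisopropylsilyloxy)phenyl]-1,3-dithian-2-yl}-5-(trityloxymethyl)dihydrofuran-2(3H)-one, via lithiated dithiane 15 (not isolated), via lactone lithium enolate 16 (not isolated)
Conditions: 12, n-BuLi, THF, −78 to −20 °C; 8, THF, −78 °C; then 14, DMPU, −78 to −40 °C; aq. NH4Cl
Reagents that add atoms: none
Why: Deprotonation of 12 gives the sulfur-stabilised benzylic anion 15, which adds in Michael fashion to the β-carbon of 8 (C2–C3 bond) to give enolate 16; 16 is then alkylated on carbon by 14 in an SN2 step (C4–C7′ bond). The closest known reaction type is the tandem conjugate addition–enolate alkylation of γ-(alkoxymethyl)butenolides with 2-lithio-2-aryl-1,3-dithianes, a three-component coupling long used for lignan lactones. No ring is closed. C3 is controlled by the γ-stereocentre: the CH2OTr group blocks one face of the planar butenolide and the bulky nucleophile enters anti to it. C4 is controlled by C3: the dithianyl group on the adjacent carbon shields its own face of the enolate, so the benzyl bromide approaches anti and the trans,trans lactone results. The step needs 1,4- rather than 1,2-addition, which the soft, hindered, delocalised aryl dithiane anion and the unhindered β-carbon secure at −78 °C. It also needs C-monoalkylation, which the reactive benzylic bromide, the polar additive DMPU (used in place of HMPA) and the tertiary, crowded nature of the alkylated α-carbon secure. The γ-stereocentre is used only for induction and is removed in step 15.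

Step 12
Reactants: 17 trans,trans dithianyl lactone
Product: 18 (3R,4R,5R)-3-[3-methoxy-4-(triisopropylsilyloxy)benzyl]-4-[3-methoxy-4-(triisopropylsilyloxy)benzoyl]-5-(trityloxymethyl)dihydrofuran-2(3H)-one
Conditions: MeI, CaCO3, MeCN/H2O (9:1), 45 °C
Reagents that add atoms: water, O
Why: Alkylative hydrolysis of the dithiane: S-methylation creates a sulfonium leaving group and water adds to the thionium ion. The CaCO3 buffer keeps trityl and silyl ethers intact, and the non-oxidative conditions spare the electron-rich arenes and avoid mercury salts.

Step 13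
Reactants: 18 keto lactone trityl ether
Product: 19 (3R,4R,5R)-5-(hydroxymethyl)-3-[3-methoxy-4-(triisopropylsilyloxy)benzyl]-4-[3-methoxy-4-(triisopropylsilyloxy)benzoyl]dihydrofuran-2(3H)-one
Conditions: TsOH·H2O (cat.), MeOH/CH2Cl2 (1:1), rt
Reagents that add atoms: none
Why: Acid-catalysed SN1 cleavage of the trityl ether, with the cation trapped by methanol. It is done while C2 is a ketone, so no acid-labile benzylic alcohol is present, and aryl TIPS ethers tolerate catalytic sulfonic acid.

Step 14
Reactants: 19 hydroxy keto lactone
Product: 20 (2R,3S,4R)-3-{hydroxy[3-methoxy-4-(triisopropylsilyloxy)phenyl]methyl}-4-[3-methoxy-4-(triisopropylsilyloxy)benzyl]pentane-1,2,5-triol (both carbinol epimers at C2 of the target numbering)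
Conditions: LiBH4, THF, 0 °C to rt
Reagents that add atoms: none
Why: Hydride reduction of the aryl ketone and of the γ-lactone to the tetraol; LiBH4 is milder toward aryl silyl ethers than LiAlH4. The carbinol configuration is irrelevant because C2 is set again in step 16.

Step 15
Reactants: 20 tetraol
Product: 23 (2R,3R)-2-{hydroxy[3-methoxy-4-(triisopropylsilyloxy)phenyl]methyl}-3-[3-methoxy-4-(triisopropylsilyloxy)benzyl]butane-1,4-diol, via hydroxy aldehyde 21 (not isolated), via lactol 22 (not isolated)
Conditions: NaIO4 (1.2 equiv), THF/H2O, 0 °C; then NaBH4, 0 °C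
Reagents that add atoms: none
Why: Periodate cleavage of the only 1,2-diol removes the exocyclic carbon as formaldehyde (reduced to methanol in the flask) and turns the former γ-carbon into the C9 aldehyde 21. This should rest as the five-membered lactol 22 with the C5 hydroxyl, which shields C3 from epimerisation, and borohydride reduces the open form to the C9 alcohol. Sulfur is already gone and the phenols are silylated, so periodate has no other site of attack.

Step 16
Reactants: 23 triol
Product: 24 {(2S,3R,4R)-4-[3-methoxy-4-(triisopropylsilyloxy)benzyl]-2-[3-methoxy-4-(triisopropylsilyloxy)phenyl]tetrahydrofuran-3-yl}methanol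
Conditions: CSA (10 mol %), CH2Cl2, 0 °C; Et3N quench
Reagents that add atoms: none
Why: Acid-catalysed cyclodehydration (SN1) through the para-oxygen-stabilised benzylic cation at C2; only the C5 hydroxyl can close a five-membered ring, since the C9 hydroxyl would give an oxetane. The aryl group takes the position trans to the C3 substituent in the envelope-like transition state, and the closure is reversible, so the 2,3-trans (2S) isomer is expected; low temperature and early quench are meant to forestall attack of the second arene on the cation.

Step 17
Reactants: 24 bis-TIPS lariciresinol; 25 stearoyl chloride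
Product: 26 {(2S,3R,4R)-4-[3-methoxy-4-(triisopropylsilyloxy)benzyl]-2-[3-methoxy-4-(triisopropylsilyloxy)phenyl]tetrahydrofuran-3-yl}methyl octadecanoate
Conditions: pyridine, DMAP (cat.), CH2Cl2, 0 °C to rt
Reagents that add atoms: none
Why: DMAP-catalysed acylation of the single free, primary hydroxyl with an acid chloride. No selectivity is needed because both phenols are still silylated.

Step 18
Reactants: 26 bis-TIPS lariciresinol stearate
Product: 27 {(2S,3R,4R)-4-(4-hydroxy-3-methoxybenzyl)-2-(4-hydroxy-3-methoxyphenyl)tetrahydrofuran-3-yl}methyl octadecanoate (target)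
Conditions: TBAF (2.2 equiv), AcOH (2.5 equiv), THF, 0 °C
Reagents that add atoms: none
Why: Fluoride cleavage of the two aryl silyl ethers, which is fast for phenolic silyl ethers. Acetic acid buffers fluoride and phenoxide so that the primary ester should neither hydrolyse nor migrate, and no acid strong enough to ionise C2 is present.

## Compound list

1 | L-ascorbic acid | OC[C@H](O)[C@H]1OC(=O)C(O)=C1O | starting material
2 | L-gulono-1,4-lactone | O=C1[C@@H](O)[C@@H](O)[C@H](O1)[C@@H](O)CO | intermediate
3 | 5,6-O-isopropylidene-L-gulono-1,4-lactone | O=C1[C@@H](O)[C@@H](O)[C@H](O1)[C@@H]1COC(C)(C)O1 | intermediate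
4 | (S)-2,2-dimethyl-1,3-dioxolane-4-carbaldehyde | CC1(C)OC[C@H](O1)C=O | intermediate
5 | methyl (triphenylphosphoranylidene)acetate | COC(=O)C=P(c1ccccc1)(c1ccccc1)c1ccccc1 | starting material
6 | methyl (Z)-3-[(4R)-2,2-dimethyl-1,3-dioxolan-4-yl]prop-2-enoate | CC1(C)OC[C@H](O1)/C=C\C(=O)OC | intermediate
7 | (R)-5-(hydroxymethyl)furan-2(5H)-one | OC[C@@H]1OC(=O)C=C1 | intermediate
8 | (R)-5-(trityloxymethyl)furan-2(5H)-one | C(c1ccccc1)(c1ccccc1)(c1ccccc1)OC[C@@H]1OC(=O)C=C1 | intermediate
9 | vanillin | COc1cc(C=O)ccc1O | starting material
10 | 3-methoxy-4-(triisopropylsilyloxy)benzaldehyde | COc1cc(C=O)ccc1O[Si](C(C)C)(C(C)C)C(C)C | intermediate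
11 | propane-1,3-dithiol | SCCCS | starting material
12 | 2-[3-methoxy-4-(triisopropylsilyloxy)phenyl]-1,3-dithiane | COc1cc(C2SCCCS2)ccc1O[Si](C(C)C)(C(C)C)C(C)C | intermediate
13 | [3-methoxy-4-(triisopropylsilyloxy)phenyl]methanol | COc1cc(CO)ccc1O[Si](C(C)C)(C(C)C)C(C)C | intermediate
14 | 3-methoxy-4-(triisopropylsilyloxy)benzyl bromide | COc1cc(CBr)ccc1O[Si](C(C)C)(C(C)C)C(C)C | intermediate
15 | 2-lithio-2-[3-methoxy-4-(triisopropylsilyloxy)phenyl]-1,3-dithiane | COc1cc(C2([Li])SCCCS2)ccc1O[Si](C(C)C)(C(C)C)C(C)C | intermediate
16 | lithium enolate of (4R,5R)-4-{2-[3-methoxy-4-(triisopropylsilyloxy)phenyl]-1,3-dithian-2-yl}-5-(trityloxymethyl)dihydrofuran-2(3H)-one | C(c1ccccc1)(c1ccccc1)(c1ccccc1)OC[C@@H]1OC(O[Li])=C[C@H]1C1(SCCCS1)c1ccc(O[Si](C(C)C)(C(C)C)C(C)C)c(OC)c1 | intermediate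
17 | (3R,4R,5R)-3-[3-methoxy-4-(triisopropylsilyloxy)benzyl]-4-{2-[3-methoxy-4-(triisopropylsilyloxy)phenyl]-1,3-dithian-2-yl}-5-(trityloxymethyl)dihydrofuran-2(3H)-one | C(c1ccccc1)(c1ccccc1)(c1ccccc1)OC[C@@H]1OC(=O)[C@H](Cc2ccc(O[Si](C(C)C)(C(C)C)C(C)C)c(OC)c2)[C@H]1C1(SCCCS1)c1ccc(O[Si](C(C)C)(C(C)C)C(C)C)c(OC)c1 | intermediate
18 | (3R,4R,5R)-3-[3-methoxy-4-(triisopropylsilyloxy)benzyl]-4-[3-methoxy-4-(triisopropylsilyloxy)benzoyl]-5-(trityloxymethyl)dihydrofuran-2(3H)-one | C(c1ccccc1)(c1ccccc1)(c1ccccc1)OC[C@@H]1OC(=O)[C@H](Cc2ccc(O[Si](C(C)C)(C(C)C)C(C)C)c(OC)c2)[C@H]1C(=O)c1ccc(O[Si](C(C)C)(C(C)C)C(C)C)c(OC)c1 | intermediate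
19 | (3R,4R,5R)-5-(hydroxymethyl)-3-[3-methoxy-4-(triisopropylsilyloxy)benzyl]-4-[3-methoxy-4-(triisopropylsilyloxy)benzoyl]dihydrofuran-2(3H)-one | OC[C@@H]1OC(=O)[C@H](Cc2ccc(O[Si](C(C)C)(C(C)C)C(C)C)c(OC)c2)[C@H]1C(=O)c1ccc(O[Si](C(C)C)(C(C)C)C(C)C)c(OC)c1 | intermediate
20 | (2R,3S,4R)-3-{hydroxy[3-methoxy-4-(triisopropylsilyloxy)phenyl]methyl}-4-[3-methoxy-4-(triisopropylsilyloxy)benzyl]pentane-1,2,5-triol, carbinol epimers | OC[C@H](O)[C@@H]([C@H](CO)Cc1ccc(O[Si](C(C)C)(C(C)C)C(C)C)c(OC)c1)C(O)c1ccc(O[Si](C(C)C)(C(C)C)C(C)C)c(OC)c1 | intermediate
21 | (2S,3R)-4-hydroxy-2-{hydroxy[3-methoxy-4-(triisopropylsilyloxy)phenyl]methyl}-3-[3-methoxy-4-(triisopropylsilyloxy)benzyl]butanal, carbinol epimers | O=C[C@@H]([C@H](CO)Cc1ccc(O[Si](C(C)C)(C(C)C)C(C)C)c(OC)c1)C(O)c1ccc(O[Si](C(C)C)(C(C)C)C(C)C)c(OC)c1 | intermediate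
22 | (3S,4R)-3-{hydroxy[3-methoxy-4-(triisopropylsilyloxy)phenyl]methyl}-4-[3-methoxy-4-(triisopropylsilyloxy)benzyl]tetrahydrofuran-2-ol, anomers and carbinol epimers | OC1OC[C@H](Cc2ccc(O[Si](C(C)C)(C(C)C)C(C)C)c(OC)c2)[C@H]1C(O)c1ccc(O[Si](C(C)C)(C(C)C)C(C)C)c(OC)c1 | intermediate
23 | (2R,3R)-2-{hydroxy[3-methoxy-4-(triisopropylsilyloxy)phenyl]methyl}-3-[3-methoxy-4-(triisopropylsilyloxy)benzyl]butane-1,4-diol, carbinol epimers | OC[C@@H]([C@H](CO)Cc1ccc(O[Si](C(C)C)(C(C)C)C(C)C)c(OC)c1)C(O)c1ccc(O[Si](C(C)C)(C(C)C)C(C)C)c(OC)c1 | intermediate
24 | {(2S,3R,4R)-4-[3-methoxy-4-(triisopropylsilyloxy)benzyl]-2-[3-methoxy-4-(triisopropylsilyloxy)phenyl]tetrahydrofuran-3-yl}methanol | OC[C@H]1[C@@H](Cc2ccc(O[Si](C(C)C)(C(C)C)C(C)C)c(OC)c2)CO[C@@H]1c1ccc(O[Si](C(C)C)(C(C)C)C(C)C)c(OC)c1 | intermediate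
25 | stearoyl chloride (octadecanoyl chloride) | CCCCCCCCCCCCCCCCCC(=O)Cl | starting material
26 | {(2S,3R,4R)-4-[3-methoxy-4-(triisopropylsilyloxy)benzyl]-2-[3-methoxy-4-(triisopropylsilyloxy)phenyl]tetrahydrofuran-3-yl}methyl octadecanoate | CCCCCCCCCCCCCCCCCC(=O)OC[C@H]1[C@@H](Cc2ccc(O[Si](C(C)C)(C(C)C)C(C)C)c(OC)c2)CO[C@@H]1c1ccc(O[Si](C(C)C)(C(C)C)C(C)C)c(OC)c1 | intermediate
27 | {(2S,3R,4R)-4-(4-hydroxy-3-methoxybenzyl)-2-(4-hydroxy-3-methoxyphenyl)tetrahydrofuran-3-yl}methyl octadecanoate | CCCCCCCCCCCCCCCCCC(=O)OC[C@H]1[C@@H](Cc2ccc(O)c(OC)c2)CO[C@@H]1c1ccc(O)c(OC)c1 | target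

## Step count and least certain steps

Total step count: 18. Longest linear sequence: 14 (steps 1 to 6, then 11 to 18).

**Step 11 (key step).** The most likely failure is incomplete trapping of enolate 16. The ionisation-prone bromide 14 may decompose, or proton transfer may quench the enolate before C-alkylation. Erosion of the second anti induction or some 1,2-addition could also lower the yield of the trans,trans isomer.
Fallback, from 8 back to 17: the two bond formations are separated. Anion 15 is added to 8 and the enolate is protonated with aqueous NH4Cl to give the trans β-dithianyl lactone F1, which can be purified by crystallisation. The enolate is then regenerated with LDA in THF at −78 °C and alkylated with freshly made 14 in the presence of DMPU, again anti to the β-substituent, to give 17.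

**Step 12.** S-Methylation at the crowded, fully substituted thioacetal carbon may be slow. Once the ketone is unmasked, C3 is α to it and the lactone oxygen is β, so prolonged warming may cause β-elimination of the carboxylate (ring opening to an enone) or epimerisation at C3.
Fallback, from 17 back to 20: the ketone is unmasked only after the lactone has been reduced. LiBH4 reduces 17 to the dithianyl diol F2. The trityl ether is removed with catalytic TsOH in methanol to give the dithianyl triol F3. MeI/CaCO3 hydrolysis then gives the keto triol F4, which is expected to rest as a cyclic hemiketal, and NaBH4 reduces it to 20.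

**Step 15.** The ring–chain equilibrium may expose the β-hydroxy aldehyde 21 under the basic borohydride conditions. That would allow epimerisation at C3, retro-aldol loss of the aryl carbinol or dehydration before the reduction is complete.
Fallback, from 20 back to 23: the aldehyde is never reduced directly. After the periodate cleavage the lactol 22 is isolated and oxidised selectively with Ag2CO3 on Celite in warm toluene to the hydroxy lactone F5. Any over-oxidation of the benzylic hydroxyl is harmless, because the next step reduces it again. LiBH4 then reduces F5 to 23.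

**Step 16.** The benzylic cation may be captured irreversibly by the second arene (Friedel–Crafts closure to an aryltetralin). Kinetic closure may also give part of the 2,3-cis epimer, or elimination to a styrene may occur.
Fallback, from 23 back to 27: the ring is closed through a quinone methide instead. Buffered TBAF desilylates 23 to the free-phenol triol F6. Its para-hydroxybenzylic alcohol forms the quinone methide under much weaker acid (dilute acetic acid or pyridinium tosylate, rt), and the C5 hydroxyl adds to it in oxa-Michael fashion to give (+)-lariciresinol F7. The primary alcohol of F7 is then acylated selectively with immobilised Candida antarctica lipase B and vinyl stearate in tert-amyl alcohol at 45 °C, giving 27 directly.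

Further compounds
F1 | step 11 | (4R,5R)-4-{2-[3-methoxy-4-(triisopropylsilyloxy)phenyl]-1,3-dithian-2-yl}-5-(trityloxymethyl)dihydrofuran-2(3H)-one | C(c1ccccc1)(c1ccccc1)(c1ccccc1)OC[C@@H]1OC(=O)C[C@H]1C1(SCCCS1)c1ccc(O[Si](C(C)C)(C(C)C)C(C)C)c(OC)c1
F2 | step 12 | (2R,3R,4R)-2-[3-methoxy-4-(triisopropylsilyloxy)benzyl]-3-{2-[3-methoxy-4-(triisopropylsilyloxy)phenyl]-1,3-dithian-2-yl}-5-(trityloxy)pentane-1,4-diol | C(c1ccccc1)(c1ccccc1)(c1ccccc1)OC[C@H](O)[C@@H]([C@H](CO)Cc1ccc(O[Si](C(C)C)(C(C)C)C(C)C)c(OC)c1)C1(SCCCS1)c1ccc(O[Si](C(C)C)(C(C)C)C(C)C)c(OC)c1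
F3 | step 12 | (2R,3R,4R)-4-[3-methoxy-4-(triisopropylsilyloxy)benzyl]-3-{2-[3-methoxy-4-(triisopropylsilyloxy)phenyl]-1,3-dithian-2-yl}pentane-1,2,5-triol | OC[C@H](O)[C@@H]([C@H](CO)Cc1ccc(O[Si](C(C)C)(C(C)C)C(C)C)c(OC)c1)C1(SCCCS1)c1ccc(O[Si](C(C)C)(C(C)C)C(C)C)c(OC)c1
F4 | step 12 | (2R,3R,4R)-4-[3-methoxy-4-(triisopropylsilyloxy)benzyl]-3-[3-methoxy-4-(triisopropylsilyloxy)benzoyl]pentane-1,2,5-triol | OC[C@H](O)[C@@H]([C@H](CO)Cc1ccc(O[Si](C(C)C)(C(C)C)C(C)C)c(OC)c1)C(=O)c1ccc(O[Si](C(C)C)(C(C)C)C(C)C)c(OC)c1
F5 | step 15 | (3S,4R)-3-{hydroxy[3-methoxy-4-(triisopropylsilyloxy)phenyl]methyl}-4-[3-methoxy-4-(triisopropylsilyloxy)benzyl]dihydrofuran-2(3H)-one, carbinol epimers | O=C1OC[C@H](Cc2ccc(O[Si](C(C)C)(C(C)C)C(C)C)c(OC)c2)[C@H]1C(O)c1ccc(O[Si](C(C)C)(C(C)C)C(C)C)c(OC)c1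
F6 | step 16 | (2R,3R)-2-[hydroxy(4-hydroxy-3-methoxyphenyl)methyl]-3-(4-hydroxy-3-methoxybenzyl)butane-1,4-diol, carbinol epimers | OC[C@@H]([C@H](CO)Cc1ccc(O)c(OC)c1)C(O)c1ccc(O)c(OC)c1
F7 | step 16 | (+)-lariciresinol, [(2S,3R,4R)-4-(4-hydroxy-3-methoxybenzyl)-2-(4-hydroxy-3-methoxyphenyl)tetrahydrofuran-3-yl]methanol | OC[C@H]1[C@@H](Cc2ccc(O)c(OC)c2)CO[C@@H]1c1ccc(O)c(OC)c1
A1 | alternative 1 | {(2S,3R)-2-[3-methoxy-4-(triisopropylsilyloxy)phenyl]-2,3-dihydrofuran-3-yl}methanol | OC[C@H]1C=CO[C@@H]1c1ccc(O[Si](C(C)C)(C(C)C)C(C)C)c(OC)c1
A2 | alternative 1 | 3-methoxy-4-(triisopropylsilyloxy)benzaldehyde dimethyl acetal | COC(OC)c1ccc(O[Si](C(C)C)(C(C)C)C(C)C)c(OC)c1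
A3 | alternative 1 | cis-fused 4-methoxy-2,6-bis[3-methoxy-4-(triisopropylsilyloxy)phenyl]-3,7-dioxabicyclo[3.3.0]octane (furofuran methyl acetal) | O2C[C@H]1[C@@H]([C@H]2c2ccc(O[Si](C(C)C)(C(C)C)C(C)C)c(OC)c2)[C@H](OC)O[C@@H]1c1ccc(O[Si](C(C)C)(C(C)C)C(C)C)c(OC)c1
A4 | alternative 1 | bis-O-triisopropylsilyl (+)-pinoresinol | O2C[C@H]1[C@@H]([C@H]2c2ccc(O[Si](C(C)C)(C(C)C)C(C)C)c(OC)c2)CO[C@@H]1c1ccc(O[Si](C(C)C)(C(C)C)C(C)C)c(OC)c1
A5 | alternative 2 | 3-[3-methoxy-4-(triisopropylsilyloxy)benzyl]cyclobutan-1-one | O=C1CC(Cc2ccc(O[Si](C(C)C)(C(C)C)C(C)C)c(OC)c2)C1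
A6 | alternative 2 | (R)-4-[3-methoxy-4-(triisopropylsilyloxy)benzyl]dihydrofuran-2(3H)-one | O=C1C[C@@H](Cc2ccc(O[Si](C(C)C)(C(C)C)C(C)C)c(OC)c2)CO1
A7 | alternative 3 | (R)-2-[(R)-{[(E)-3-(3-methoxy-4-(triisopropylsilyloxy)phenyl)prop-2-en-1-yl]oxy}[3-methoxy-4-(triisopropylsilyloxy)phenyl]methyl]oxirane | COc1cc(/C=C/CO[C@@H]([C@H]2CO2)c2ccc(O[Si](C(C)C)(C(C)C)C(C)C)c(OC)c2)ccc1O[Si](C(C)C)(C(C)C)C(C)C
A8 | alternative 3 | bis-O-triisopropylsilyl (+)-lariciresinol (identical with 24) | OC[C@H]1[C@@H](Cc2ccc(O[Si](C(C)C)(C(C)C)C(C)C)c(OC)c2)CO[C@@H]1c1ccc(O[Si](C(C)C)(C(C)C)C(C)C)c(OC)c1
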